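Remark on the chemistry (assumption): (triisopropylsilyloxy)acetylene is treated as not purchasable and is made in step 7; "prenyl" means 3‑methylbut‑2‑enyl throughout.

## Structural features

The target 21 is a flavone: a benzo ring A fused through C4a–C8a to a 4‑pyranone ring C, with ring B (2‑methoxy‑4‑hydroxyphenyl) on C2 and a prenyl chain on C3. Ring A has the phloroglucinol pattern, with oxygen on C5, C7 and C8a and hydrogen on C6 and C8. Ring B holds one methyl ether (C2') that must stay distinct from the free phenol at C4'. There is no stereocentre, and the side‑chain alkene carries two identical methyl groups, so the problems are regiochemical and chemoselective only. The fragile groups are the trisubstituted prenyl alkene (strong acid, electrophiles, oxidants, hydrogenation) and three phenols of different acidity, the 5‑OH being hydrogen‑bonded to the C4 carbonyl. The real difficulty is the fully substituted C2=C3 bond, where a hindered ortho‑substituted aryl group and the prenyl chain are neighbours, and the need to put carbon on a phloroglucinol‑type ring only where wanted. The key step exploits the C5(OH)–C6(H)–C7(O)–C8(H) segment of ring A. C8 and C5 are the two carbons of a ketene attached to C8a, C6 and C7 are the two carbons of an oxygen‑bearing alkyne, and the C4a=C8a bond is the C3=C2 double bond of a preformed pyranone.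

## Logic of the disconnections

**21 ⇒ 20.** The two O–Si bonds at O7 and O4' are cut. Both phenols carry the same silyl group, so one fluoride step ends the synthesis and no acid meets the prenyl group late. The demand is that the ring B silyl ether, put on in the first step, survives amide bases, dilute acid and light.

**20 ⇒ 12 + 16.** Ring A is removed by cutting C4a–C5, C5–C6, C7–C8 and, as a retro‑migration, C8–C8a. This leaves a monocyclic pyranone 12 and the two‑carbon alkyne 16. The forward cascade passes through 17, 18 and 19. The four‑membered intermediate 18 carries the silyloxy group on C3 and the pyranonyl group on C4; a 4‑siloxy isomer cannot arise from this polarity and would not place oxygen on C7. The demands are that the ketene carbonyl carbon bonds to the unsubstituted carbon of 16, that no OH group is present to trap the ketene, and that the light excites the diazo chromophore only.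

**16 ⇒ 13.** The O–Si and C–O bonds are cut, going back to a metal acetylide that is oxidised to the ynolate 15 and silylated. The demand is silylation on oxygen and not on carbon, which calls for a bulky silyl electrophile.

**12 ⇒ 10.** The C=N bond at the diazo carbon is cut. The diazo group is put onto the methyl group of a methyl ketone by diazo transfer, instead of making a C–C bond between a carboxylic acid derivative and a diazoalkane. This avoids a diazoalkane, an acid chloride beside the prenyl group and a hydroxide step beside the aryl silyl ether, and it saves a step. The demand is that the acetyl methyl is the only enolisable position of 10, which it is.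

**10 ⇒ 8 (through 9).** The ring O–C2 bond of the pyranone is cut and the acetyl carbonyl is masked as a ketal, giving the open 1,3,5‑triketone 8. The mask keeps a fourth carbonyl out of the chain, which would invite five‑membered ring closure. The demand is that the ring closes before the ketal is opened, under acid mild enough for the prenyl group.

**8 ⇒ 6 + 7.** The bond between the chain methylene and the ketal‑bearing acyl carbon is cut. This is the γ‑acylation of a β‑diketone dianion by a non‑enolisable ester. The demand is excess base, because the product is more acidic than the starting diketone.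

**6 ⇒ 4 + 5.** The bond between the central carbon of the diketone and the prenyl CH2 is cut. The prenyl group goes on when the future C3 is the only doubly activated carbon, before any aromatic ring that could compete exists. The demand is mono C‑alkylation over O‑alkylation.

**4 ⇒ 2 + 3.** The bond between the ketone methyl carbon and the acetyl carbon is cut. The demand is an acylation free of alkoxide, which could attack the aryl silyl ether.

**2 ⇒ 1.** The O–Si bond on ring B is cut, back to the purchasable acetophenone.

## Other disconnections considered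

**Alternative 1:** The cut runs through C2–C1' and C3–CH2(prenyl), leaving an intact chromone, a ring B organometallic and 5. The cuprate from [2‑methoxy‑4‑(methoxymethoxy)phenyl]magnesium bromide A2 and CuBr·SMe2 (monovalent copper) would add to C2 of 5,7‑bis(methoxymethoxy)‑4H‑chromen‑4‑one A1. The enolate would then be alkylated at C3 by 5 to give the trans chroman‑4‑one A3 (racemic), the electrophile approaching anti to the new C2 aryl group. Dehydrogenation across C2–C3 and acidic removal of three acetals would follow.
- In favour: three simple components, both substituents of the crowded C2=C3 bond set in one flask with unambiguous regiochemistry, and rings A and B bought instead of built. The two stereocentres need no control because both are erased.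
- Against: a chromone with a 5‑alkoxy group peri to the carbonyl is a reluctant acceptor, and the ortho‑methoxy aryl nucleophile is hindered. The chromanone enolate can expel the C8a phenoxide or alkylate on oxygen or twice. The late dehydrogenation must remove a hindered C3–H beside allylic C–H bonds and electron‑rich rings. The last step is acidic with the prenyl group present.
- Comparison: it is more convergent and better on step count (about six or seven operations against nine). It is ionic and needs no lamp, which is an advantage on scale. The chosen plan reaches the flavone oxidation level without redox adjustment and ends with a neutral fluoride step. Its risk lies early, on cheap material, whereas this alternative concentrates risk in its last two steps.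

**Alternative 2:** The cut is C4–C4a. (Z)‑3‑[3,5‑Bis(allyloxy)phenoxy]‑3‑[4‑(allyloxy)‑2‑methoxyphenyl]‑2‑prenylacryloyl chloride A4, activated by SnCl4 at low temperature, would acylate the ortho carbon of its aryloxy ring and close ring C to the tris‑allyl ether A5. Pd(PPh3)4 (zerovalent palladium) with an allyl scavenger would then free the three phenols.
- In favour: the aryloxy ring is symmetric and very nucleophilic, so both ortho positions are equivalent and ring closure has no regiochemical question. Ring A is bought.
- Against: A4 is a tetrasubstituted enol ether whose Z geometry must be made and kept while flanked by a hindered aryl group and the prenyl chain. Acid chloride formation and SnCl4 expose the prenyl alkene and the allyl ethers to HCl and a strong Lewis acid (hydrochlorination, cation–olefin reactions, ether cleavage).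
- Comparison: on protecting‑group economy it equals the chosen plan (one global deprotection), and on equipment it is better (no photochemistry). The length is expected to be similar. The chosen plan has no geometry to control, because the ring opening of 18 is reversible and only the reactive isomer 19 is drained, and it uses no Lewis acid beside the prenyl group.

**Alternative 3:** The cuts are C1'–C2' and C5'–C6', so ring B is built. 2‑Ethynyl‑5,7‑bis(methoxymethoxy)‑3‑prenyl‑4H‑chromen‑4‑one A6 and 1,1‑dimethoxy‑3‑(trimethylsilyloxy)buta‑1,3‑diene A7 would combine in a Diels–Alder reaction. The diene CH2 terminus bonds to the terminal alkyne carbon, and loss of methanol and of the silyl group aromatises the adduct to A8.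
- In favour: the 2'‑methoxy/4'‑hydroxy pattern follows from the polarity of A7, and the 4'‑OH emerges free and already distinct from the methyl ether with no protecting group on ring B. This is better than the chosen plan. The reaction is thermal.
- Against: A6 needs an ethynyl group placed on C2 next to the prenyl chain, which is a multistep task. Its alkyne is activated only vinylogously and is shielded by the prenyl group. The ketene acetal A7 may add in a conjugate sense without ring closure. Two acetals must finally be removed with acid beside the prenyl group.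
- Comparison: both plans build an arene from an alkyne by a pericyclic sequence whose regiochemistry comes from a polarised oxygenated partner, and are equal on that point. This alternative builds the simpler, non‑fused ring and needs no lamp, which is equal or better in operational terms. The chosen plan is expected to be equal or shorter in steps and has the milder end game.

Key step: step 8

## Route

Step 1
Reactants: 1 4'-hydroxy-2'-methoxyacetophenone
Product: 2 2'-methoxy-4'-(triisopropylsilyloxy)acetophenone
Conditions: i-Pr3SiCl (1.2 equiv), imidazole (2.5 equiv), DMF, 0 °C to rt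
Reagents that add atoms: chlorotriisopropylsilane, CC(C)[Si](Cl)(C(C)C)C(C)C
Why: Imidazole-promoted O-silylation of the only OH group; the bulky aryl triisopropylsilyl ether should tolerate the amide bases, dilute acid and light used later and leaves with fluoride together with the silyl group that the key step brings to O7.

Step 2
Reactants: 2 2'-methoxy-4'-(triisopropylsilyloxy)acetophenone; 3 1-acetyl-1H-benzotriazole
Product: 4 1-[2-methoxy-4-(triisopropylsilyloxy)phenyl]butane-1,3-dione
Conditions: MgBr2·OEt2 (2.5 equiv), i-Pr2NEt (3 equiv), 3 (1.2 equiv), CH2Cl2, rt; 1 M HCl work-up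
Reagents that add atoms: none
Why: Crossed Claisen-type C-acylation by soft enolisation: MgBr2 bound to the carbonyl and the ortho-methoxy oxygen acidifies the methyl ketone enough for the amine base, the magnesium enolate is acylated by the acylbenzotriazole, and the magnesium diketonate formed resists a second acylation; no alkoxide is present to attack the aryl silyl ether.

Step 3
Reactants: 4 1-[2-methoxy-4-(triisopropylsilyloxy)phenyl]butane-1,3-dione; 5 prenyl bromide (1-bromo-3-methylbut-2-ene)
Product: 6 1-[2-methoxy-4-(triisopropylsilyloxy)phenyl]-2-(3-methylbut-2-enyl)butane-1,3-dione (racemic)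
Conditions: K2CO3 (1.5 equiv), 5 (1.05 equiv), acetone, 45 °C
Reagents that add atoms: none
Why: C-alkylation of a β-diketone enolate by a soft primary allylic bromide (SN2, no allylic transposition); one equivalent of bromide limits dialkylation; the new centre forms racemic, is enolisable and is erased in step 5.

Step 4
Reactants: 6 1-[2-methoxy-4-(triisopropylsilyloxy)phenyl]-2-(3-methylbut-2-enyl)butane-1,3-dione; 7 ethyl 2,2-diethoxypropanoate
Product: 8 6,6-diethoxy-1-[2-methoxy-4-(triisopropylsilyloxy)phenyl]-2-(3-methylbut-2-enyl)heptane-1,3,5-trione (racemic)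
Conditions: LiN(i-Pr)2 (3.2 equiv), THF, −78 to 0 °C; 7 (1.3 equiv), −78 to 0 °C; aq NH4Cl
Reagents that add atoms: none
Why: Hauser-type γ-acylation of a β-diketone dianion: the second deprotonation can only occur at the methyl group, the terminal carbanion is the most nucleophilic site, the ketal ester cannot enolise, and the extra base takes up the more acidic triketone as it forms.

Step 5
Reactants: 8 6,6-diethoxy-1-[2-methoxy-4-(triisopropylsilyloxy)phenyl]-2-(3-methylbut-2-enyl)heptane-1,3,5-trione
Product: 10 2-acetyl-6-[2-methoxy-4-(triisopropylsilyloxy)phenyl]-5-(3-methylbut-2-enyl)-4H-pyran-4-one, via ketal-protected pyranone 9 (not isolated)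
Conditions: TsOH·H2O (0.2 equiv), toluene, 50 °C; then 2 M aq HCl, THF, 40 °C
Reagents that add atoms: water, O
Why: Acid-catalysed cyclodehydration of a 1,3,5-triketone to a 4-pyranone (enol oxygen adds to the far carbonyl, then water is lost) is run nearly anhydrous first so that the ring closes before the ketal opens; aqueous acid then hydrolyses the ketal to the acetyl group. Once the ring is closed the prenyl group has no neighbouring OH to cyclise onto, and aryl triisopropylsilyl ethers resist dilute acid.

Step 6
Reactants: 10 2-acetyl-6-[2-methoxy-4-(triisopropylsilyloxy)phenyl]-5-(3-methylbut-2-enyl)-4H-pyran-4-one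
Product: 12 2-diazo-1-{6-[2-methoxy-4-(triisopropylsilyloxy)phenyl]-5-(3-methylbut-2-enyl)-4-oxo-4H-pyran-2-yl}ethanone, via trifluoroacetyl diketone 11 (not isolated)
Conditions: LiN(SiMe3)2 (1.1 equiv), THF, −78 °C; CF3CO2CH2CF3 (1.2 equiv), −78 °C; 1 M HCl work-up; then 4-AcNHC6H4SO2N3 (1.5 equiv), Et3N (1.5 equiv), H2O (1 equiv), MeCN, rt
Reagents that add atoms: 4-acetamidobenzenesulfonyl azide, CC(=O)Nc1ccc(cc1)S(=O)(=O)N=[N+]=[N-]
Why: Detrifluoroacetylative diazo transfer: the kinetic enolate of the methyl ketone (the only enolisable site) is C-trifluoroacetylated, the resulting 1,3-diketone adds the sulfonyl azide under amine base, and fragmentation expels the trifluoroacetyl group on the sulfonamide nitrogen to leave the diazomethyl ketone.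

Step 7
Reactants: 13 acetylene
Product: 16 (triisopropylsilyloxy)acetylene, via lithium acetylide 14 (not isolated), via lithium ethynolate 15 (not isolated)
Conditions: n-BuLi (1.0 equiv), excess 13, THF, −78 °C; t-BuOOLi [from t-BuOOH and LiN(SiMe3)2, THF, −78 °C], −78 to −10 °C; i-Pr3SiOTf (1.1 equiv), −78 to 0 °C; cold pentane/aq NaHCO3 work-up
Reagents that add atoms: tert-butyl hydroperoxide, CC(C)(C)OO; triisopropylsilyl trifluoromethanesulfonate, CC(C)[Si](OS(=O)(=O)C(F)(F)F)(C(C)C)C(C)C
Why: Oxidation of a lithium acetylide by lithium tert-butyl peroxide (attack of the carbanion on the O–O bond) gives the ynolate; the hard, bulky silyl triflate should silylate it on oxygen, and the bulk of the silyl group retards the 1,3-shift to a silylketene.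

Step 8
Reactants: 12 2-diazo-1-{6-[2-methoxy-4-(triisopropylsilyloxy)phenyl]-5-(3-methylbut-2-enyl)-4-oxo-4H-pyran-2-yl}ethanone; 16 (triisopropylsilyloxy)acetylene
Product: 20 5-hydroxy-2-[2-methoxy-4-(triisopropylsilyloxy)phenyl]-3-(3-methylbut-2-enyl)-7-(triisopropylsilyloxy)-4H-chromen-4-one, via pyranonylketene 17 (not isolated), via siloxycyclobutenone 18 (not isolated), via dienylketene 19 (not isolated)
Conditions: 16 (2.5 equiv), degassed ClCH2CH2Cl (0.05 M), hν (medium-pressure Hg lamp, uranium-glass filter, λ > 340 nm), 25 °C; then dark, 80 °C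
Reagents that add atoms: none
Why: Excitation of the diazo ketone expels N2 and the pyranonyl group migrates (Wolff rearrangement) to give ketene 17, which creates the C8–C8a bond. Ketene 17 and the electron-rich alkyne 16 then undergo a (2+2) cycloaddition in which the electrophilic ketene carbonyl carbon bonds to the nucleophilic unsubstituted alkyne carbon (C5–C6) and the ketene α-carbon to the oxygen-bearing carbon (C7–C8), giving the 3-siloxy-4-pyranonylcyclobutenone 18. A four-electron electrocyclic opening of 18 (by light or at 80 °C) gives dienylketene 19, and because this opening is reversible the isomer with the ketene carbon cis to the pyranone is continually supplied. Ring A closes by a thermal six-electron disrotatory electrocyclisation that joins the ketene carbon to pyranone C3 (C4a–C5), and tautomerisation with loss of the C4a hydrogen gives the phenol, hydrogen-bonded to the C4 carbonyl. The closest known reaction type is the Danheiser benzannulation of α,β-unsaturated and heteroaryl diazomethyl ketones with siloxyalkynes. No stereocentre is created; the one in 18 is erased. The selectivity needed is regiochemical: the polarised siloxyalkyne places oxygen on C7 and not C6, and pyranone C3 is the only carbon next to the ketene-bearing C2, so closure can only occur toward C4a. Chemoselectivity rests on the substrate: the prenyl alkene lies across the ring from the ketene and cannot reach it, no OH group is present to trap the ketene, and the filtered light excites the diazo chromophore but should leave the pyranone alone.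

Step 9
Reactants: 20 5-hydroxy-2-[2-methoxy-4-(triisopropylsilyloxy)phenyl]-3-(3-methylbut-2-enyl)-7-(triisopropylsilyloxy)-4H-chromen-4-one
Product: 21 5,7-dihydroxy-2-(4-hydroxy-2-methoxyphenyl)-3-(3-methylbut-2-enyl)-4H-chromen-4-one
Conditions: Bu4NF (2.5 equiv), AcOH (2.5 equiv), THF, 0 °C to rt
Reagents that add atoms: none
Why: Fluoride cleaves both aryl silyl ethers (strong Si–F bond, phenoxide leaving groups); acetic acid buffers the phenoxides so that the prenyl group and the chelated 5-OH are not disturbed, and the methyl ether is untouched.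

## Compound list

1 | 4'-hydroxy-2'-methoxyacetophenone | COc1cc(O)ccc1C(C)=O | starting material
2 | 2'-methoxy-4'-(triisopropylsilyloxy)acetophenone | COc1cc(O[Si](C(C)C)(C(C)C)C(C)C)ccc1C(C)=O | intermediate
3 | 1-acetyl-1H-benzotriazole | CC(=O)n1nnc2ccccc12 | starting material
4 | 1-[2-methoxy-4-(triisopropylsilyloxy)phenyl]butane-1,3-dione | COc1cc(O[Si](C(C)C)(C(C)C)C(C)C)ccc1C(=O)CC(C)=O | intermediate
5 | prenyl bromide (1-bromo-3-methylbut-2-ene) | CC(C)=CCBr | starting material
6 | 1-[2-methoxy-4-(triisopropylsilyloxy)phenyl]-2-(3-methylbut-2-enyl)butane-1,3-dione (racemic; enolisable centre) | COc1cc(O[Si](C(C)C)(C(C)C)C(C)C)ccc1C(=O)C(CC=C(C)C)C(C)=O | intermediate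
7 | ethyl 2,2-diethoxypropanoate | CCOC(=O)C(C)(OCC)OCC | starting material
8 | 6,6-diethoxy-1-[2-methoxy-4-(triisopropylsilyloxy)phenyl]-2-(3-methylbut-2-enyl)heptane-1,3,5-trione (racemic; enolisable centre) | COc1cc(O[Si](C(C)C)(C(C)C)C(C)C)ccc1C(=O)C(CC=C(C)C)C(=O)CC(=O)C(C)(OCC)OCC | intermediate
9 | 2-(1,1-diethoxyethyl)-6-[2-methoxy-4-(triisopropylsilyloxy)phenyl]-5-(3-methylbut-2-enyl)-4H-pyran-4-one | CCOC(C)(OCC)c1cc(=O)c(CC=C(C)C)c(-c2ccc(O[Si](C(C)C)(C(C)C)C(C)C)cc2OC)o1 | intermediate
10 | 2-acetyl-6-[2-methoxy-4-(triisopropylsilyloxy)phenyl]-5-(3-methylbut-2-enyl)-4H-pyran-4-one | CC(=O)c1cc(=O)c(CC=C(C)C)c(-c2ccc(O[Si](C(C)C)(C(C)C)C(C)C)cc2OC)o1 | intermediate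
11 | 4,4,4-trifluoro-1-{6-[2-methoxy-4-(triisopropylsilyloxy)phenyl]-5-(3-methylbut-2-enyl)-4-oxo-4H-pyran-2-yl}butane-1,3-dione | O=C(CC(=O)C(F)(F)F)c1cc(=O)c(CC=C(C)C)c(-c2ccc(O[Si](C(C)C)(C(C)C)C(C)C)cc2OC)o1 | intermediate
12 | 2-diazo-1-{6-[2-methoxy-4-(triisopropylsilyloxy)phenyl]-5-(3-methylbut-2-enyl)-4-oxo-4H-pyran-2-yl}ethanone | [N-]=[N+]=CC(=O)c1cc(=O)c(CC=C(C)C)c(-c2ccc(O[Si](C(C)C)(C(C)C)C(C)C)cc2OC)o1 | intermediate
13 | acetylene | C#C | starting material
14 | lithium acetylide | [Li]C#C | intermediate
15 | lithium ethynolate | [Li+].[O-]C#C | intermediate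
16 | (triisopropylsilyloxy)acetylene | C#CO[Si](C(C)C)(C(C)C)C(C)C | intermediate
17 | 2-{6-[2-methoxy-4-(triisopropylsilyloxy)phenyl]-5-(3-methylbut-2-enyl)-4-oxo-4H-pyran-2-yl}ethen-1-one (pyranonylketene) | O=C=Cc1cc(=O)c(CC=C(C)C)c(-c2ccc(O[Si](C(C)C)(C(C)C)C(C)C)cc2OC)o1 | intermediate
18 | 4-{6-[2-methoxy-4-(triisopropylsilyloxy)phenyl]-5-(3-methylbut-2-enyl)-4-oxo-4H-pyran-2-yl}-3-(triisopropylsilyloxy)cyclobut-2-en-1-one (racemic) | O=C1C=C(O[Si](C(C)C)(C(C)C)C(C)C)C1c1cc(=O)c(CC=C(C)C)c(-c2ccc(O[Si](C(C)C)(C(C)C)C(C)C)cc2OC)o1 | intermediate
19 | (3E)-4-{6-[2-methoxy-4-(triisopropylsilyloxy)phenyl]-5-(3-methylbut-2-enyl)-4-oxo-4H-pyran-2-yl}-3-(triisopropylsilyloxy)buta-1,3-dien-1-one (ketene carbon cis to the pyranone) | O=C=C/C(O[Si](C(C)C)(C(C)C)C(C)C)=C\c1cc(=O)c(CC=C(C)C)c(-c2ccc(O[Si](C(C)C)(C(C)C)C(C)C)cc2OC)o1 | intermediate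
20 | 5-hydroxy-2-[2-methoxy-4-(triisopropylsilyloxy)phenyl]-3-(3-methylbut-2-enyl)-7-(triisopropylsilyloxy)-4H-chromen-4-one | COc1cc(O[Si](C(C)C)(C(C)C)C(C)C)ccc1-c1oc2cc(O[Si](C(C)C)(C(C)C)C(C)C)cc(O)c2c(=O)c1CC=C(C)C | intermediate
21 | 5,7-dihydroxy-2-(4-hydroxy-2-methoxyphenyl)-3-(3-methylbut-2-enyl)-4H-chromen-4-one | COc1cc(O)ccc1-c1oc2cc(O)cc(O)c2c(=O)c1CC=C(C)C | target

## Step count and least certain steps

Total step count: 9. Longest linear sequence: 8 steps (steps 1–6, 8 and 9); step 7 is a one-step side branch.

**Step 8 (key step).**
- What may go wrong: competitive light absorption by the arylpyranone chromophore and by the flavone as it builds up, which slows the Wolff rearrangement and lets ketene dimerisation or a second ketene addition to 18 take over. The thermal opening of 18 may also stall, and the O7 silyl group may be lost from the acidic product.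
- Fallback (ketene generated thermally instead of by light), from 12 back to 20:
  - A silver-catalysed Wolff rearrangement of 12 in wet THF [PhCO2Ag (0.1 equiv), Et3N, THF–H2O, rt] should give {6-[2-methoxy-4-(triisopropylsilyloxy)phenyl]-5-(3-methylbut-2-enyl)-4-oxo-4H-pyran-2-yl}acetic acid F1, kept cold because such acids decarboxylate easily.
  - 1-Chloro-N,N,2-trimethylprop-1-en-1-amine in CH2Cl2 at 0 °C should convert it, without free HCl, into {6-[2-methoxy-4-(triisopropylsilyloxy)phenyl]-5-(3-methylbut-2-enyl)-4-oxo-4H-pyran-2-yl}acetyl chloride F2.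
  - Slow addition of Et3N to F2 and 16 in toluene should generate 17 by dehydrochlorination and trap it as 18. Heating at 80–110 °C should carry 18 through 19 to 20.

**Step 7.**
- What may go wrong: disproportionation of 14 on warming before the oxidation is complete, silylation of 15 on carbon instead of oxygen, and loss of the volatile product or its 1,3-silyl shift during isolation.
- Fallback (an alkyl ynol ether with a fluoride-labile alkyl group in place of the silyl ynol ether), from 12 back to 21:
  - 2-(Trimethylsilyl)ethanol, KH and trichloroethylene in THF should give (E)-[2-(1,2-dichlorovinyloxy)ethyl]trimethylsilane F3.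
  - n-BuLi (2.2 equiv, −78 °C) and then methanol should give [2-(ethynyloxy)ethyl]trimethylsilane F4.
  - Irradiation of 12 with F4 under the conditions of step 8 should give 5-hydroxy-2-[2-methoxy-4-(triisopropylsilyloxy)phenyl]-3-(3-methylbut-2-enyl)-7-[2-(trimethylsilyl)ethoxy]-4H-chromen-4-one F5.
  - CsF or Bu4NF in DMF at 60 °C should remove the aryl silyl ether and the 2-(trimethylsilyl)ethyl group (β-elimination) and give 21 directly.

**Step 4.**
- What may go wrong: slow acylation by the hindered ketal ester, so that proton exchange between dianion and product, O-acylation, or retro-Claisen cleavage of the 2-substituted diketone by liberated ethoxide compete.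
- Fallback (a more electrophilic C2 unit, and the diazo ketone made by acyl substitution instead of diazo transfer), from 6 back to 12, bypassing 8–11:
  - The dianion of 6 and diethyl oxalate should give ethyl 6-[2-methoxy-4-(triisopropylsilyloxy)phenyl]-5-(3-methylbut-2-enyl)-2,4,6-trioxohexanoate F6.
  - TsOH·H2O (cat.) in toluene at 50 °C should close it to ethyl 6-[2-methoxy-4-(triisopropylsilyloxy)phenyl]-5-(3-methylbut-2-enyl)-4-oxo-4H-pyran-2-carboxylate F7.
  - LiOH in THF–H2O at 0 °C should give 6-[2-methoxy-4-(triisopropylsilyloxy)phenyl]-5-(3-methylbut-2-enyl)-4-oxo-4H-pyran-2-carboxylic acid F8.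
  - 1-Chloro-N,N,2-trimethylprop-1-en-1-amine should give 6-[2-methoxy-4-(triisopropylsilyloxy)phenyl]-5-(3-methylbut-2-enyl)-4-oxo-4H-pyran-2-carbonyl chloride F9.
  - Me3SiCHN2 (2 equiv) in MeCN–THF at 0 °C, then aqueous work-up, should give 12.
  - This reserve brings back a diazoalkane reagent and a hydroxide step, which is why it is not the first choice.

**Step 5.**
- What may go wrong: addition of an enol OH of 8 across the prenyl alkene before the pyranone closes, ketal hydrolysis ahead of ring closure followed by five-membered closure, and slow hydrolysis of the ketal once it sits on the electron-poor ring, which would call for acid strong enough to attack the prenyl group or the aryl silyl ether.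
- Fallback (the acetyl carbonyl revealed by oxidation instead of hydrolysis), from 6 back to 10:
  - Racemic ethyl lactate with Et3SiCl and imidazole should give ethyl 2-(triethylsilyloxy)propanoate F10.
  - The dianion of 6, formed as in step 4, should be acylated by F10 to give 1-[2-methoxy-4-(triisopropylsilyloxy)phenyl]-2-(3-methylbut-2-enyl)-6-(triethylsilyloxy)heptane-1,3,5-trione F11 (diastereomer mixture).
  - TsOH·H2O (cat.) in MeOH at rt should remove the triethylsilyl group and close the ring to 2-(1-hydroxyethyl)-6-[2-methoxy-4-(triisopropylsilyloxy)phenyl]-5-(3-methylbut-2-enyl)-4H-pyran-4-one F12 (racemic).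
  - Dess–Martin periodinane with NaHCO3 in CH2Cl2 should oxidise it to 10.

## Further compounds

F1 | step 8 | {6-[2-methoxy-4-(triisopropylsilyloxy)phenyl]-5-(3-methylbut-2-enyl)-4-oxo-4H-pyran-2-yl}acetic acid | OC(=O)Cc1cc(=O)c(CC=C(C)C)c(-c2ccc(O[Si](C(C)C)(C(C)C)C(C)C)cc2OC)o1
F2 | step 8 | {6-[2-methoxy-4-(triisopropylsilyloxy)phenyl]-5-(3-methylbut-2-enyl)-4-oxo-4H-pyran-2-yl}acetyl chloride | ClC(=O)Cc1cc(=O)c(CC=C(C)C)c(-c2ccc(O[Si](C(C)C)(C(C)C)C(C)C)cc2OC)o1
F3 | step 7 | (E)-[2-(1,2-dichlorovinyloxy)ethyl]trimethylsilane | Cl/C=C(/Cl)OCC[Si](C)(C)C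
F4 | step 7 | [2-(ethynyloxy)ethyl]trimethylsilane | C#COCC[Si](C)(C)C
F5 | step 7 | 5-hydroxy-2-[2-methoxy-4-(triisopropylsilyloxy)phenyl]-3-(3-methylbut-2-enyl)-7-[2-(trimethylsilyl)ethoxy]-4H-chromen-4-one | COc1cc(O[Si](C(C)C)(C(C)C)C(C)C)ccc1-c1oc2cc(OCC[Si](C)(C)C)cc(O)c2c(=O)c1CC=C(C)C
F6 | step 4 | ethyl 6-[2-methoxy-4-(triisopropylsilyloxy)phenyl]-5-(3-methylbut-2-enyl)-2,4,6-trioxohexanoate (racemic; enolisable centre) | CCOC(=O)C(=O)CC(=O)C(CC=C(C)C)C(=O)c1ccc(O[Si](C(C)C)(C(C)C)C(C)C)cc1OC
F7 | step 4 | ethyl 6-[2-methoxy-4-(triisopropylsilyloxy)phenyl]-5-(3-methylbut-2-enyl)-4-oxo-4H-pyran-2-carboxylate | CCOC(=O)c1cc(=O)c(CC=C(C)C)c(-c2ccc(O[Si](C(C)C)(C(C)C)C(C)C)cc2OC)o1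
F8 | step 4 | 6-[2-methoxy-4-(triisopropylsilyloxy)phenyl]-5-(3-methylbut-2-enyl)-4-oxo-4H-pyran-2-carboxylic acid | OC(=O)c1cc(=O)c(CC=C(C)C)c(-c2ccc(O[Si](C(C)C)(C(C)C)C(C)C)cc2OC)o1
F9 | step 4 | 6-[2-methoxy-4-(triisopropylsilyloxy)phenyl]-5-(3-methylbut-2-enyl)-4-oxo-4H-pyran-2-carbonyl chloride | ClC(=O)c1cc(=O)c(CC=C(C)C)c(-c2ccc(O[Si](C(C)C)(C(C)C)C(C)C)cc2OC)o1
F10 | step 5 | ethyl 2-(triethylsilyloxy)propanoate (racemic) | CCOC(=O)C(C)O[Si](CC)(CC)CC
F11 | step 5 | 1-[2-methoxy-4-(triisopropylsilyloxy)phenyl]-2-(3-methylbut-2-enyl)-6-(triethylsilyloxy)heptane-1,3,5-trione (diastereomer mixture, racemic) | CC[Si](CC)(CC)OC(C)C(=O)CC(=O)C(CC=C(C)C)C(=O)c1ccc(O[Si](C(C)C)(C(C)C)C(C)C)cc1OC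
F12 | step 5 | 2-(1-hydroxyethyl)-6-[2-methoxy-4-(triisopropylsilyloxy)phenyl]-5-(3-methylbut-2-enyl)-4H-pyran-4-one (racemic) | CC(O)c1cc(=O)c(CC=C(C)C)c(-c2ccc(O[Si](C(C)C)(C(C)C)C(C)C)cc2OC)o1
A1 | alternative 1 | 5,7-bis(methoxymethoxy)-4H-chromen-4-one | COCOc1cc(OCOC)c2c(=O)ccoc2c1
A2 | alternative 1 | [2-methoxy-4-(methoxymethoxy)phenyl]magnesium bromide | COCOc1ccc([Mg]Br)c(OC)c1
A3 | alternative 1 | trans-2-[2-methoxy-4-(methoxymethoxy)phenyl]-5,7-bis(methoxymethoxy)-3-(3-methylbut-2-enyl)chroman-4-one (racemic; the (2R,3S) enantiomer is drawn) | COCOc1ccc([C@@H]2Oc3cc(OCOC)cc(OCOC)c3C(=O)[C@H]2CC=C(C)C)c(OC)c1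
A4 | alternative 2 | (Z)-3-[3,5-bis(allyloxy)phenoxy]-3-[4-(allyloxy)-2-methoxyphenyl]-2-(3-methylbut-2-enyl)acryloyl chloride | ClC(=O)/C(CC=C(C)C)=C(\Oc1cc(OCC=C)cc(OCC=C)c1)c1ccc(OCC=C)cc1OC
A5 | alternative 2 | 5,7-bis(allyloxy)-2-[4-(allyloxy)-2-methoxyphenyl]-3-(3-methylbut-2-enyl)-4H-chromen-4-one | C=CCOc1ccc(-c2oc3cc(OCC=C)cc(OCC=C)c3c(=O)c2CC=C(C)C)c(OC)c1
A6 | alternative 3 | 2-ethynyl-5,7-bis(methoxymethoxy)-3-(3-methylbut-2-enyl)-4H-chromen-4-one | C#Cc1oc2cc(OCOC)cc(OCOC)c2c(=O)c1CC=C(C)C
A7 | alternative 3 | 1,1-dimethoxy-3-(trimethylsilyloxy)buta-1,3-diene | COC(OC)=CC(=C)O[Si](C)(C)C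
A8 | alternative 3 | 2-(4-hydroxy-2-methoxyphenyl)-5,7-bis(methoxymethoxy)-3-(3-methylbut-2-enyl)-4H-chromen-4-one | COc1cc(O)ccc1-c1oc2cc(OCOC)cc(OCOC)c2c(=O)c1CC=C(C)C
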